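**Strategy**

Ring B is read as a Diels–Alder ring: the tertiary carbinol C8 lies para to the ring-fusion carbon C5, and its oxygen is trans to the C9 CH2O arm. With C8–OH masked as a formyl group (Baeyer–Villiger retron), C8=C9 becomes an (E)-enal and C5 the siloxy carbon of a pentadiene. One catalytic asymmetric [4+2] cycloaddition of these two acyclic pieces closes ring B by joining C7 to C8 (and C9 to C10) and sets C8 and C9. C10, C5, C4 and C3 are then relayed by substrate control while ring A is annulated (Robinson annulation, reductive hydroxymethylation, hydride reduction); Mitsunobu etherification with umbelliferone and angeloylation finish.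

Key step: step 3

Remark on labels: atoms carry terpenoid (drimane) numbers; ring A = C1–C5 and C10, ring B = C5–C10; C3 is the secondary carbinol, C4 bears a methyl and C23H2O, C8 bears OH and a methyl, C9 bears C11H2O.

Remark (assumption): the (R)-configured catalyst of step 3 is assumed, by analogy with 2-substituted acroleins, to give the enantiomer drawn for 6; if the sense of induction is opposite, the (S)-catalyst is used.

**Route**

Step 1
Reactants: 1 2-[(triisopropylsilyl)oxy]acetaldehyde; 2 2-(triphenyl-λ5-phosphanylidene)propanal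
Product: 3 (2E)-2-methyl-4-[(triisopropylsilyl)oxy]but-2-enal
Conditions: toluene, 80 °C
Reagents that add atoms: none
Why: Wittig olefination with the formyl-stabilised ylide should give the E enal (formyl trans to CH2OSi), the geometry that later encodes the C8/C9 relationship.

Step 2
Reactants: 4 pent-1-en-3-one (ethyl vinyl ketone)
Product: 5 triisopropyl[(3Z)-penta-1,3-dien-3-yloxy]silane
Conditions: iPr3SiOSO2CF3, Et3N, Et2O, 0 °C to rt
Reagents that add atoms: triisopropylsilyl trifluoromethanesulfonate, CC(C)[Si](OS(=O)(=O)C(F)(F)F)(C(C)C)C(C)C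
Why: Silyl enol ether formation by soft enolisation on the ethyl side of the vinyl ketone should give the Z enol ether, that is the diene whose terminal methyl points outward in the s-cis form.

Step 3
Reactants: 3 (2E)-2-methyl-4-[(triisopropylsilyl)oxy]but-2-enal; 5 triisopropyl[(3Z)-penta-1,3-dien-3-yloxy]silane
Product: 7 (1S,2S)-1,3-dimethyl-4-oxo-2-{[(triisopropylsilyl)oxy]methyl}cyclohexane-1-carbaldehyde (C3 epimers), via silyl enol ether cycloadduct 6 (not isolated)
Conditions: (R)-3,3-diphenyl-1-(2-methylphenyl)tetrahydro-1H,3H-pyrrolo[1,2-c][1,3,2]oxazaborole (C24H24BNO, 20 mol %), HN(SO2CF3)2 (18 mol %), CH2Cl2, −78 to −40 °C; then CF3CO2H, CH2Cl2, 0 °C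
Reagents that add atoms: none
Why: The protonated oxazaborolidine binds the formyl group of 3 and lowers its LUMO, so diene 5 adds in a concerted, asynchronous [4+2] cycloaddition in which C9–C10 bonding is ahead and the C7–C8 bond closes the ring; the closest known reaction type is the chiral oxazaborolidinium-catalysed Diels–Alder reaction of 2-silyloxydienes with α-substituted enals. Ring B closes as a six-membered carbocycle by suprafacial [4+2] cycloaddition of two acyclic partners. The quaternary C8 and the tertiary C9 are set together: their relative configuration (formyl trans to CH2OSi, methyl cis) follows from the E geometry of 3, their absolute configuration from the catalyst, which leaves one face of the bound enal open. C10 forms as an epimer mixture of no consequence, because it is enolised again in step 5. The step needs para regioselectivity (siloxy carbon C5 and formyl-bearing C8 in a 1,4 relation), secured by the siloxy group, which makes C10 the nucleophilic diene terminus, and by the formyl group, which makes C9 the electrophilic carbon; it also needs addition to C=C and not to C=O, secured by the α-methyl enal held s-trans on boron. Trifluoroacetic acid then protonates C6 of the enol ether and releases the ketone without touching the alkyl silyl ether.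

Step 4
Reactants: 7 (1S,2S)-1,3-dimethyl-4-oxo-2-{[(triisopropylsilyl)oxy]methyl}cyclohexane-1-carbaldehyde
Product: 9 (3R,4S)-4-hydroxy-2,4-dimethyl-3-{[(triisopropylsilyl)oxy]methyl}cyclohexan-1-one (C2 epimers), via formate ester 8 (not isolated)
Conditions: mCPBA (1.1 equiv), NaHCO3, CH2Cl2, 0 °C; then K2CO3 (cat.), MeOH, 0 °C
Reagents that add atoms: 3-chloroperoxybenzoic acid, O=C(OO)c1cccc(Cl)c1
Why: Baeyer–Villiger oxidation: the peracid should add to the formyl group far faster than to the buffered ring ketone, the tertiary C8 migrates in preference to hydrogen and with retention of configuration, and methanolysis of the formate frees the C8 hydroxyl.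

Step 5
Reactants: 9 (3R,4S)-4-hydroxy-2,4-dimethyl-3-{[(triisopropylsilyl)oxy]methyl}cyclohexan-1-one; 4 pent-1-en-3-one
Product: 11 (4aS,5R,6S)-6-hydroxy-1,4a,6-trimethyl-5-{[(triisopropylsilyl)oxy]methyl}-4,4a,5,6,7,8-hexahydronaphthalen-2(3H)-one, via Michael adduct 10 (not isolated)
Conditions: KOH (0.2 equiv), MeOH, 0 °C to rt; then KOH (1 equiv), MeOH, 60 °C
Reagents that add atoms: none
Why: Robinson annulation: the more substituted enolate should add to the vinyl ketone at C10 on the face anti to the C9 CH2OSi group (the face of the small C8 hydroxyl), so that the C10 methyl ends cis to the C9 arm and the C8 methyl, and aldol condensation then gives the C4=C5 enone of ring A.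

Step 6
Reactants: 11 (4aS,5R,6S)-6-hydroxy-1,4a,6-trimethyl-5-{[(triisopropylsilyl)oxy]methyl}-4,4a,5,6,7,8-hexahydronaphthalen-2(3H)-one
Product: 13 (1S,4aR,5R,6S,8aS)-6-hydroxy-1-(hydroxymethyl)-1,4a,6-trimethyl-5-{[(triisopropylsilyl)oxy]methyl}octahydronaphthalen-2(1H)-one, via dilithium enolate alkoxide 12 (not isolated)
Conditions: Li (2.5 equiv), NH3 (l)/THF, −78 °C, no added proton donor; NH3 removed; then CH2O (gas), THF, −78 to −40 °C; aq. NH4Cl
Reagents that add atoms: formaldehyde, C=O
Why: Dissolving-metal (Birch-type) enone reduction with enolate trapping: axial protonation at C5 should give the trans ring fusion, and the lithium enolate takes up formaldehyde at C4 on the face opposite the axial C10 methyl, so that CH2OH becomes equatorial and the C4 methyl axial.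

Step 7
Reactants: 13 (1S,4aR,5R,6S,8aS)-6-hydroxy-1-(hydroxymethyl)-1,4a,6-trimethyl-5-{[(triisopropylsilyl)oxy]methyl}octahydronaphthalen-2(1H)-one
Product: 14 (1S,2R,4aR,5R,6S,8aS)-1-(hydroxymethyl)-1,4a,6-trimethyl-5-{[(triisopropylsilyl)oxy]methyl}decahydronaphthalene-2,6-diol
Conditions: NaBH4, MeOH/CH2Cl2, −20 to 0 °C
Reagents that add atoms: none
Why: Borohydride reduction by axial hydride attack, on the face away from the axial C4 methyl, should give the equatorial C3 alcohol trans to the C4 hydroxymethyl group.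

Step 8
Reactants: 14 (1S,2R,4aR,5R,6S,8aS)-1-(hydroxymethyl)-1,4a,6-trimethyl-5-{[(triisopropylsilyl)oxy]methyl}decahydronaphthalene-2,6-diol
Product: 15 3,23-O-isopropylidene acetal of 14 (acetonide silyl ether)
Conditions: Me2C(OMe)2, pyridinium p-toluenesulfonate (cat.), CH2Cl2, rt
Reagents that add atoms: 2,2-dimethoxypropane, COC(C)(C)OC
Why: Acid-catalysed acetal exchange (acetonide formation) should tie the C3 hydroxyl and the C23 hydroxyl into a six-membered dioxane, while the tertiary C8 hydroxyl has no free partner.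

Step 9
Reactants: 15 3,23-O-isopropylidene acetal of 14
Product: 16 acetonide diol with free C11 and C8 hydroxyls
Conditions: Bu4NF, THF, rt
Reagents that add atoms: none
Why: Fluoride-mediated desilylation cleaves the primary silyl ether and leaves the acetonide and the tertiary alcohol untouched.

Step 10
Reactants: 16 acetonide diol with free C11 and C8 hydroxyls; 17 7-hydroxy-2H-chromen-2-one (umbelliferone)
Product: 18 acetonide C11 aryl ether
Conditions: PPh3, diisopropyl azodicarboxylate, THF, 0 to 45 °C
Reagents that add atoms: none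
Why: Mitsunobu etherification: the acidic phenol should displace the oxyphosphonium of the primary C11 alcohol in an SN2 step, while the tertiary C8 hydroxyl cannot be activated.

Step 11
Reactants: 18 acetonide C11 aryl ether
Product: 19 (1S,2R,4aR,5R,6S,8aS)-1-(hydroxymethyl)-1,4a,6-trimethyl-5-{[(2-oxo-2H-chromen-7-yl)oxy]methyl}decahydronaphthalene-2,6-diol
Conditions: AcOH/H2O (4:1), 45 °C
Reagents that add atoms: none
Why: Mild acid hydrolysis of the isopropylidene acetal, which the aryl ether, the lactone and the tertiary alcohol should tolerate.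

Step 12
Reactants: 19 (1S,2R,4aR,5R,6S,8aS)-1-(hydroxymethyl)-1,4a,6-trimethyl-5-{[(2-oxo-2H-chromen-7-yl)oxy]methyl}decahydronaphthalene-2,6-diol; 20 (2Z)-2-methylbut-2-enoic acid (angelic acid)
Product: 22 [(1S,2R,4aR,5R,6S,8aS)-2,6-dihydroxy-1,4a,6-trimethyl-5-{[(2-oxo-2H-chromen-7-yl)oxy]methyl}decahydronaphthalen-1-yl]methyl (2Z)-2-methylbut-2-enoate, via mixed anhydride 21 (not isolated)
Conditions: 20, 2,4,6-Cl3C6H2COCl, Et3N, toluene, rt; then 19 (limiting), toluene, 60 °C
Reagents that add atoms: none
Why: Yamaguchi-type esterification through the mixed anhydride, without a nucleophilic catalyst, should acylate the primary C23 hydroxyl in preference to the hindered secondary C3 and tertiary C8 hydroxyls and keep the Z geometry of the angelate.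

**Compound list**

1 | 2-[(triisopropylsilyl)oxy]acetaldehyde | O=CCO[Si](C(C)C)(C(C)C)C(C)C | starting material
2 | 2-(triphenyl-λ5-phosphanylidene)propanal | CC(C=O)=P(c1ccccc1)(c1ccccc1)c1ccccc1 | starting material
3 | (2E)-2-methyl-4-[(triisopropylsilyl)oxy]but-2-enal | O=C/C(C)=C/CO[Si](C(C)C)(C(C)C)C(C)C | intermediate
4 | pent-1-en-3-one (ethyl vinyl ketone) | C=CC(=O)CC | starting material
5 | triisopropyl[(3Z)-penta-1,3-dien-3-yloxy]silane | C=C/C(O[Si](C(C)C)(C(C)C)C(C)C)=C/C | intermediate
6 | (1S,6S)-1,5-dimethyl-4-[(triisopropylsilyl)oxy]-6-{[(triisopropylsilyl)oxy]methyl}cyclohex-3-ene-1-carbaldehyde (C5 epimers) | O=C[C@@]1(C)CC=C(O[Si](C(C)C)(C(C)C)C(C)C)C(C)[C@@H]1CO[Si](C(C)C)(C(C)C)C(C)C | intermediate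
7 | (1S,2S)-1,3-dimethyl-4-oxo-2-{[(triisopropylsilyl)oxy]methyl}cyclohexane-1-carbaldehyde (C3 epimers) | O=C[C@@]1(C)CCC(=O)C(C)[C@@H]1CO[Si](C(C)C)(C(C)C)C(C)C | intermediate
8 | (1S,2R)-1,3-dimethyl-4-oxo-2-{[(triisopropylsilyl)oxy]methyl}cyclohexyl formate (C3 epimers) | O=CO[C@@]1(C)CCC(=O)C(C)[C@@H]1CO[Si](C(C)C)(C(C)C)C(C)C | intermediate
9 | (3R,4S)-4-hydroxy-2,4-dimethyl-3-{[(triisopropylsilyl)oxy]methyl}cyclohexan-1-one (C2 epimers) | O[C@@]1(C)CCC(=O)C(C)[C@@H]1CO[Si](C(C)C)(C(C)C)C(C)C | intermediate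
10 | (2S,3R,4S)-4-hydroxy-2,4-dimethyl-2-(3-oxopentyl)-3-{[(triisopropylsilyl)oxy]methyl}cyclohexan-1-one | O=C1CC[C@](C)(O)[C@@H](CO[Si](C(C)C)(C(C)C)C(C)C)[C@]1(C)CCC(=O)CC | intermediate
11 | (4aS,5R,6S)-6-hydroxy-1,4a,6-trimethyl-5-{[(triisopropylsilyl)oxy]methyl}-4,4a,5,6,7,8-hexahydronaphthalen-2(3H)-one | CC1=C2CC[C@](C)(O)[C@@H](CO[Si](C(C)C)(C(C)C)C(C)C)[C@]2(C)CCC1=O | intermediate
12 | dilithium salt: C3 enolate (C3=C4) of the trans-fused ketone with the C8 alkoxide | [Li+].[Li+].CC1[C@H]2CC[C@](C)([O-])[C@@H](CO[Si](C(C)C)(C(C)C)C(C)C)[C@]2(C)CCC=1[O-] | intermediate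
13 | (1S,4aR,5R,6S,8aS)-6-hydroxy-1-(hydroxymethyl)-1,4a,6-trimethyl-5-{[(triisopropylsilyl)oxy]methyl}octahydronaphthalen-2(1H)-one | OC[C@]1(C)[C@H]2CC[C@](C)(O)[C@@H](CO[Si](C(C)C)(C(C)C)C(C)C)[C@]2(C)CCC1=O | intermediate
14 | (1S,2R,4aR,5R,6S,8aS)-1-(hydroxymethyl)-1,4a,6-trimethyl-5-{[(triisopropylsilyl)oxy]methyl}decahydronaphthalene-2,6-diol | OC[C@]1(C)[C@H]2CC[C@](C)(O)[C@@H](CO[Si](C(C)C)(C(C)C)C(C)C)[C@]2(C)CC[C@H]1O | intermediate
15 | acetonide of 14: 2,2-dimethyl-1,3-dioxane across the C3 oxygen and the C23 oxygen; C11 silyl ether and C8 hydroxyl kept; stereocentres as in 14 | CC1(C)OC[C@]2(C)[C@H]3CC[C@](C)(O)[C@@H](CO[Si](C(C)C)(C(C)C)C(C)C)[C@]3(C)CC[C@H]2O1 | intermediate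
16 | acetonide diol: 15 without the silyl group (free primary C11 hydroxyl, free tertiary C8 hydroxyl) | CC1(C)OC[C@]2(C)[C@H]3CC[C@](C)(O)[C@@H](CO)[C@]3(C)CC[C@H]2O1 | intermediate
17 | 7-hydroxy-2H-chromen-2-one (umbelliferone) | Oc1ccc2ccc(=O)oc2c1 | starting material
18 | acetonide aryl ether: 16 with the C11 oxygen bound to C7 of the coumarin | CC1(C)OC[C@]2(C)[C@H]3CC[C@](C)(O)[C@@H](COc4ccc5ccc(=O)oc5c4)[C@]3(C)CC[C@H]2O1 | intermediate
19 | (1S,2R,4aR,5R,6S,8aS)-1-(hydroxymethyl)-1,4a,6-trimethyl-5-{[(2-oxo-2H-chromen-7-yl)oxy]methyl}decahydronaphthalene-2,6-diol | OC[C@]1(C)[C@H]2CC[C@](C)(O)[C@@H](COc3ccc4ccc(=O)oc4c3)[C@]2(C)CC[C@H]1O | intermediate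
20 | (2Z)-2-methylbut-2-enoic acid (angelic acid) | C/C=C(/C)C(=O)O | starting material
21 | (2Z)-2-methylbut-2-enoic 2,4,6-trichlorobenzoic anhydride | C/C=C(/C)C(=O)OC(=O)c1c(Cl)cc(Cl)cc1Cl | intermediate
22 | [(1S,2R,4aR,5R,6S,8aS)-2,6-dihydroxy-1,4a,6-trimethyl-5-{[(2-oxo-2H-chromen-7-yl)oxy]methyl}decahydronaphthalen-1-yl]methyl (2Z)-2-methylbut-2-enoate (CNP0139045.1) | C/C=C(/C)C(=O)OC[C@]1(C)[C@H]2CC[C@](C)(O)[C@@H](COc3ccc4ccc(=O)oc4c3)[C@]2(C)CC[C@H]1O | target

**Step count and risks**

Total step count: 12. Longest linear sequence: 11 steps (steps 1 and 3 to 12; step 2 is the one-step side branch to the diene).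

The three steps most likely to fail:

Step 3 (key step). What may go wrong: slow turnover of the chiral catalyst with a trisubstituted enal and a terminally substituted diene, or poor facial selectivity, so that the adduct forms in low enantiomeric purity. The fallback sets out from 3 and 5 and comes back at 7; it replaces asymmetric catalysis by achiral acid catalysis followed by resolution. With HN(SO2CF3)2 alone (5 mol %, CH2Cl2, −78 °C) the cycloaddition should give 6 together with the enantiomeric cycloadduct F1. CF3CO2H then gives 7 together with the enantiomeric keto aldehyde F2. Condensation of this racemate with (1S,2S)-N,N′-dimethyl-1,2-diphenylethane-1,2-diamine (MgSO4, CH2Cl2) should give two diastereomers, the imidazolidine of 7 F3 and the imidazolidine of the enantiomer F4, to be separated by chromatography. Two-phase hydrolysis of F3 (aqueous oxalic acid/Et2O) releases 7 and the diamine.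

Step 5. What may go wrong: Michael addition at the less hindered C6 instead of C10, polymerisation of the vinyl ketone under protic base, or attack on the wrong enolate face. The fallback sets out from 9 and comes back at 11; it replaces the equilibrating Michael addition by trapping of a regiospecifically formed enolate. Me3SiCl, Et3N, DMF, 100 °C should convert 9 into the thermodynamic (C5=C10) silyl enol ether, also silylated at the C8 hydroxyl, the bis(trimethylsilyl) compound F8. MeLi (THF, 0 °C) releases the lithium enolate F9 without equilibration. It is trapped at −78 °C with 2-(trimethylsilyl)pent-1-en-3-one F11, which is made from commercial (1-bromoethenyl)trimethylsilane by Mg insertion, addition to propanal to give 2-(trimethylsilyl)pent-1-en-3-ol F10, and oxidation with Dess–Martin periodinane. The silyl group stabilises the adduct enolate and suppresses polymerisation, giving the silylated diketone F12. KOH, MeOH, 60 °C then removes both trimethylsilyl groups and effects the aldol condensation to 11.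

Step 4. What may go wrong: the peracid attacks the ring ketone (ring expansion to a lactone), or hydrogen migrates instead of C8 (over-oxidation to the carboxylic acid). The fallback sets out from 7 and comes back at 9; it replaces the oxygen insertion by a radical decarboxylative oxygenation. Chlorite oxidation (NaClO2, NaH2PO4, 2-methylbut-2-ene, t-BuOH/H2O) should give the keto acid F5. Activation ((COCl)2, cat. DMF; then sodium 2-thioxopyridin-1(2H)-olate, C5H4NNaOS) gives the thiohydroxamate ester F6. Visible light, O2 and t-BuSH in toluene at 0 °C (Barton decarboxylation with oxygen trapping) should give the tertiary hydroperoxide F7 through a C8 radical that takes up O2 anti to the neighbouring C9 substituent. P(OMe)3 reduces F7 to 9. In this variant C8 is set by substrate control and no longer by retention.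

Further compounds

F1 | step 3 | (1R,6R)-1,5-dimethyl-4-[(triisopropylsilyl)oxy]-6-{[(triisopropylsilyl)oxy]methyl}cyclohex-3-ene-1-carbaldehyde (enantiomer of 6) | O=C[C@]1(C)CC=C(O[Si](C(C)C)(C(C)C)C(C)C)C(C)[C@H]1CO[Si](C(C)C)(C(C)C)C(C)C
F2 | step 3 | (1R,2R)-1,3-dimethyl-4-oxo-2-{[(triisopropylsilyl)oxy]methyl}cyclohexane-1-carbaldehyde (enantiomer of 7) | O=C[C@]1(C)CCC(=O)C(C)[C@H]1CO[Si](C(C)C)(C(C)C)C(C)C
F3 | step 3 | imidazolidine (aminal) of 7 with (1S,2S)-N,N′-dimethyl-1,2-diphenylethane-1,2-diamine | CN1C(N(C)[C@@H](c2ccccc2)[C@@H]1c1ccccc1)[C@@]1(C)CCC(=O)C(C)[C@@H]1CO[Si](C(C)C)(C(C)C)C(C)C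
F4 | step 3 | imidazolidine (aminal) of F2 with (1S,2S)-N,N′-dimethyl-1,2-diphenylethane-1,2-diamine | CN1C(N(C)[C@@H](c2ccccc2)[C@@H]1c1ccccc1)[C@]1(C)CCC(=O)C(C)[C@H]1CO[Si](C(C)C)(C(C)C)C(C)C
F5 | step 4 | (1S,2S)-1,3-dimethyl-4-oxo-2-{[(triisopropylsilyl)oxy]methyl}cyclohexane-1-carboxylic acid | OC(=O)[C@@]1(C)CCC(=O)C(C)[C@@H]1CO[Si](C(C)C)(C(C)C)C(C)C
F6 | step 4 | 2-thioxopyridin-1(2H)-yl ester of F5 | S=c1ccccn1OC(=O)[C@@]1(C)CCC(=O)C(C)[C@@H]1CO[Si](C(C)C)(C(C)C)C(C)C
F7 | step 4 | (3R,4S)-4-hydroperoxy-2,4-dimethyl-3-{[(triisopropylsilyl)oxy]methyl}cyclohexan-1-one | OO[C@@]1(C)CCC(=O)C(C)[C@@H]1CO[Si](C(C)C)(C(C)C)C(C)C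
F8 | step 5 | trimethylsilyl enol ether (C5=C10) of 9 with the C8 hydroxyl as trimethylsilyl ether | C[Si](C)(C)O[C@@]1(C)CCC(O[Si](C)(C)C)=C(C)[C@@H]1CO[Si](C(C)C)(C(C)C)C(C)C
F9 | step 5 | lithium enolate (C5=C10) from F8 | [Li+].C[Si](C)(C)O[C@@]1(C)CCC([O-])=C(C)[C@@H]1CO[Si](C(C)C)(C(C)C)C(C)C
F10 | step 5 | 2-(trimethylsilyl)pent-1-en-3-ol | C=C(C(O)CC)[Si](C)(C)C
F11 | step 5 | 2-(trimethylsilyl)pent-1-en-3-one | C=C(C(=O)CC)[Si](C)(C)C
F12 | step 5 | Michael adduct of F9 and F11: C10-quaternary diketone with C–SiMe3 α to the side-chain ketone and C8–OSiMe3 | O=C1CC[C@](C)(O[Si](C)(C)C)[C@@H](CO[Si](C(C)C)(C(C)C)C(C)C)[C@]1(C)CC(C(=O)CC)[Si](C)(C)C
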